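**Plan**

- Feature: in the 2,2-dimethyl-2,5-dihydrofuran (ring O, C6, C7=C8, C9Me2) the exocyclic, fully substituted C5=C6 alkene holds the ring oxygen trans to the formyl carbon on C5 and cis to C4. That is the imprint of an anti addition of the C9 hydroxyl and a metal across a C5≡C6 alkyne.
- Cuts, in retrosynthetic order: ring O–C6 together with C5–CHO carbon (oxypalladation–methoxycarbonylation of a (Z)-enynol); C6–C7 (Sonogashira); C5≡C6 back to a C5 aldehyde (one-carbon homologation); C3–C4 (aldehyde/nitrodiene Michael addition, the C3 carboxyl travelling as CH2NO2).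
- Forward: the open chain is joined from a nitrodiene and 4,4-dimethoxybutanal, the alkyne and the tert-butyl ester are installed, the (Z)-iodoalkenol arm is coupled, and the only ring closes in step 13. The C5 ester is then taken to the aldehyde and acid unmasks ketone, aldehyde and carboxylic acid.
- Stereochemistry: C3 (R) and C4 (S) both arise in the enamine-catalysed Michael step (catalyst-controlled face, syn-selective open transition state). The Z alkene comes from diimide reduction of an iodoalkyne, the E tetrasubstituted alkene from the anti addition itself.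

Key step: step 13

Remark: the (R)-configured diphenylprolinol silyl ether is assumed to induce, with nitrodiene 9, the mirror image of the sense established for the (S)-catalyst with β-aryl nitroalkenes.

**Route**

Step 1
Reactants: 1 2-(3-chloropropyl)-2-methyl-1,3-dioxolane; 2 prop-2-yn-1-ol
Product: 4 2-[3-(2-methyl-1,3-dioxolan-2-yl)propyl]prop-2-en-1-ol, via Grignard reagent 3 (not isolated)
Conditions: 1 (2.5 equiv), Mg, BrCH2CH2Br (cat.), THF, reflux; then 2, CuI (10 mol%), THF, 0 °C to rt; aq. NH4Cl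
Reagents that add atoms: none
Why: Copper-catalysed anti-carbomagnesiation of the magnesium alkoxide of prop-2-yn-1-ol delivers the alkyl group of 3 to the internal alkyne carbon through a five-membered oxamagnesacycle, so protonation should give the 2-substituted allylic alcohol, one equivalent of 3 being consumed as base for the hydroxyl.

Step 2
Reactants: 4 2-[3-(2-methyl-1,3-dioxolan-2-yl)propyl]prop-2-en-1-ol
Product: 5 2-methylidene-5-(2-methyl-1,3-dioxolan-2-yl)pentanal
Conditions: MnO2 (activated, excess), CH2Cl2, rt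
Reagents that add atoms: none
Why: Heterogeneous allylic oxidation with activated MnO2 should stop at the 2-substituted acrolein under neutral conditions that leave the dioxolane untouched.

Step 3
Reactants: 5 2-methylidene-5-(2-methyl-1,3-dioxolan-2-yl)pentanal; 6 nitromethane
Product: 7 racemic 3-methylidene-6-(2-methyl-1,3-dioxolan-2-yl)-1-nitrohexan-2-ol
Conditions: 6 (5 equiv), KOt-Bu (10 mol%), THF/t-BuOH, 0 °C; AcOH quench
Reagents that add atoms: none
Why: Henry reaction under kinetic control, in which the nitronate adds to the aldehyde carbonyl faster than to the β-position of the enal at low temperature; the carbinol centre formed is racemic and is removed in step 4.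

Step 4
Reactants: 7 racemic 3-methylidene-6-(2-methyl-1,3-dioxolan-2-yl)-1-nitrohexan-2-ol
Product: 9 2-methyl-2-[(5E)-4-methylidene-6-nitrohex-5-en-1-yl]-1,3-dioxolane, via mesylate 8 (not isolated)
Conditions: MsCl, Et3N, CH2Cl2, −20 to 0 °C
Reagents that add atoms: none
Why: Mesylation followed by E1cB elimination of the β-nitro mesylate should give the conjugated nitrodiene as the thermodynamically preferred E isomer, which is kept cold in solution and used at once because 1-nitrodienes polymerise.

Step 5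
Reactants: 10 methyl 4,4-dimethoxybutanoate
Product: 11 4,4-dimethoxybutanal
Conditions: i-Bu2AlH (1.05 equiv), CH2Cl2, −78 °C; aq. potassium sodium tartrate
Reagents that add atoms: none
Why: Partial reduction of the methyl ester with one equivalent of i-Bu2AlH at −78 °C, where the tetrahedral aluminium hemiacetal survives until work-up, should give the aldehyde with the dimethyl acetal intact.

Step 6
Reactants: 11 4,4-dimethoxybutanal; 9 2-methyl-2-[(5E)-4-methylidene-6-nitrohex-5-en-1-yl]-1,3-dioxolane
Product: 12 (2S,3R)-2-(2,2-dimethoxyethyl)-4-methylidene-7-(2-methyl-1,3-dioxolan-2-yl)-3-(nitromethyl)heptanal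
Conditions: 11 (1.5 equiv), (R)-α,α-diphenylprolinol trimethylsilyl ether (10 mol%), 4-nitrophenol (10 mol%), toluene, 0 °C to rt
Reagents that add atoms: none
Why: Enamine-catalysed asymmetric Michael addition of an aldehyde to a nitroalkene: the E-enamine of 11, shielded on one face by the diphenyl(silyloxy)methyl group, should add 1,4 to the nitroalkene of 9 through an open synclinal transition state, so the (R)-catalyst sets C4 as S and C3 as R in a syn relationship.

Step 7
Reactants: 12 (2S,3R)-2-(2,2-dimethoxyethyl)-4-methylidene-7-(2-methyl-1,3-dioxolan-2-yl)-3-(nitromethyl)heptanal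
Product: 13 (3S,4R)-3-(2,2-dimethoxyethyl)-5-methylidene-8-(2-methyl-1,3-dioxolan-2-yl)-4-(nitromethyl)oct-1-yne
Conditions: dimethyl (1-diazo-2-oxopropyl)phosphonate (1.5 equiv), K2CO3 (2 equiv), MeOH, 0 °C to rt
Reagents that add atoms: dimethyl (1-diazo-2-oxopropyl)phosphonate, CC(=O)C(=[N+]=[N-])P(=O)(OC)OC
Why: Seyferth–Gilbert homologation in its Ohira–Bestmann form: the diazomethylphosphonate anion released by methanolysis adds to the aldehyde, and loss of phosphate and nitrogen with 1,2-shift in the alkylidene carbene gives the terminal alkyne under carbonate conditions in which α-branched aldehydes normally keep their configuration.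

Step 8
Reactants: 13 (3S,4R)-3-(2,2-dimethoxyethyl)-5-methylidene-8-(2-methyl-1,3-dioxolan-2-yl)-4-(nitromethyl)oct-1-yne
Product: 14 (2R,3S)-3-(2,2-dimethoxyethyl)-2-[5-(2-methyl-1,3-dioxolan-2-yl)pent-1-en-2-yl]pent-4-ynoic acid
Conditions: NaNO2 (3 equiv), AcOH (10 equiv), DMSO, 35 °C
Reagents that add atoms: sodium nitrite, [Na+].[O-]N=O; water, O
Why: Oxidative Nef-type conversion of a primary nitroalkane (nitrosation to the nitrolic acid, then hydrolysis through the nitrile oxide) should give the carboxylic acid directly under weakly acidic conditions that neither epimerise C3 nor move the alkene into conjugation and that spare acetal, ketal and alkyne.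

Step 9
Reactants: 14 (2R,3S)-3-(2,2-dimethoxyethyl)-2-[5-(2-methyl-1,3-dioxolan-2-yl)pent-1-en-2-yl]pent-4-ynoic acid
Product: 15 tert-butyl (2R,3S)-3-(2,2-dimethoxyethyl)-2-[5-(2-methyl-1,3-dioxolan-2-yl)pent-1-en-2-yl]pent-4-ynoate
Conditions: tert-butyl 2,2,2-trichloroacetimidate (3 equiv), cyclohexane/CH2Cl2, rt
Reagents that add atoms: tert-butyl 2,2,2-trichloroacetimidate, CC(C)(C)OC(=N)C(Cl)(Cl)Cl
Why: Imidate alkylation of the carboxylic acid (the acid itself protonates the trichloroacetimidate, which then transfers the tert-butyl group) forms the ester without base, so the C3–H next to the carboxyl is never deprotonated.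

Step 10
Reactants: 16 2-methylbut-3-yn-2-ol
Product: 17 4-iodo-2-methylbut-3-yn-2-ol
Conditions: N-iodosuccinimide, AgNO3 (10 mol%), acetone, rt, dark
Reagents that add atoms: N-iodosuccinimide, O=C1CCC(=O)N1I
Why: Silver-catalysed electrophilic iodination of the terminal alkyne through the silver acetylide gives the 1-iodoalkyne.

Step 11
Reactants: 17 4-iodo-2-methylbut-3-yn-2-ol
Product: 18 (3Z)-4-iodo-2-methylbut-3-en-2-ol
Conditions: 2-nitrobenzenesulfonylhydrazide, Et3N, THF/i-PrOH, rt
Reagents that add atoms: none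
Why: Diimide released from the sulfonyl hydrazide transfers two hydrogens in a concerted syn fashion to the iodoalkyne, which should give the Z-iodoalkene without hydrogenolysis of the C–I bond.

Step 12
Reactants: 15 tert-butyl (2R,3S)-3-(2,2-dimethoxyethyl)-2-[5-(2-methyl-1,3-dioxolan-2-yl)pent-1-en-2-yl]pent-4-ynoate; 18 (3Z)-4-iodo-2-methylbut-3-en-2-ol
Product: 19 tert-butyl (2R,3S,6Z)-3-(2,2-dimethoxyethyl)-8-hydroxy-8-methyl-2-[5-(2-methyl-1,3-dioxolan-2-yl)pent-1-en-2-yl]non-6-en-4-ynoate
Conditions: PdCl2(PPh3)2 (3 mol%), CuI (6 mol%), Et3N, THF, rt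
Reagents that add atoms: none
Why: Sonogashira coupling of the terminal alkyne with the alkenyl iodide proceeds with retention of the Z geometry and tolerates the free tertiary alcohol, the ester and the acetals.

Step 13
Reactants: 19 tert-butyl (2R,3S,6Z)-3-(2,2-dimethoxyethyl)-8-hydroxy-8-methyl-2-[5-(2-methyl-1,3-dioxolan-2-yl)pent-1-en-2-yl]non-6-en-4-ynoate
Product: 20 1-tert-butyl 5-methyl (2R,3S,4E)-3-(2,2-dimethoxyethyl)-4-(5,5-dimethylfuran-2(5H)-ylidene)-2-[5-(2-methyl-1,3-dioxolan-2-yl)pent-1-en-2-yl]pentanedioate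
Conditions: PdCl2(MeCN)2 (10 mol%), p-benzoquinone (1.5 equiv), CO (1 atm), MeOH, 0 °C to rt
Reagents that add atoms: carbon monoxide, [C-]#[O+]; methanol, CO
Why: Divalent palladium binds the C5≡C6 alkyne and the C9 hydroxyl, held alongside by the Z-configured C7=C8 alkene, attacks C6 from the face opposite the metal, leaving an alkenylpalladium at C5 trans to oxygen; CO insertion and methanolysis of the acylpalladium then give the methyl ester and zerovalent palladium, which benzoquinone returns to the divalent state. The closest known reaction type is the oxidative cyclisation–alkoxycarbonylation of alkynols and of (Z)-2-en-4-yn-1-ols to (E)-alkoxycarbonylmethylene oxacycles. The single ring, the 2,5-dihydrofuran, closes in the 5-exo-dig mode. No stereocentre is formed; the E geometry of the tetrasubstituted alkene follows from anti addition and from CO insertion with retention at C5, and C3 and C4 are not touched in the neutral medium. The step needs 5-exo over 6-endo closure, secured by the Z-enyne geometry and the conjugation gained in the dienyl ether, and carbonylation ahead of protodepalladation, favoured by CO-saturated methanol at low temperature with no free acid present. The quaternary C9 rules out tautomerisation to a furan, and the hydroxyl, the better and better-placed nucleophile, should outrun the tert-butyl ester carbonyl.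

Step 14
Reactants: 20 1-tert-butyl 5-methyl (2R,3S,4E)-3-(2,2-dimethoxyethyl)-4-(5,5-dimethylfuran-2(5H)-ylidene)-2-[5-(2-methyl-1,3-dioxolan-2-yl)pent-1-en-2-yl]pentanedioate
Product: 21 tert-butyl (2R,3S,4E)-3-(2,2-dimethoxyethyl)-4-(5,5-dimethylfuran-2(5H)-ylidene)-5-hydroxy-2-[5-(2-methyl-1,3-dioxolan-2-yl)pent-1-en-2-yl]pentanoate
Conditions: i-Bu2AlH (2.3 equiv), CH2Cl2, −78 °C; aq. potassium sodium tartrate
Reagents that add atoms: none
Why: Hydride reduction with i-Bu2AlH at −78 °C should take the unhindered methyl ester, a vinylogous carbonate, to the allylic alcohol while the tert-butyl ester, attached to a carbon flanked by two branched substituents, and the ketal-masked ketone stay untouched.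

Step 15
Reactants: 21 tert-butyl (2R,3S,4E)-3-(2,2-dimethoxyethyl)-4-(5,5-dimethylfuran-2(5H)-ylidene)-5-hydroxy-2-[5-(2-methyl-1,3-dioxolan-2-yl)pent-1-en-2-yl]pentanoate
Product: 22 tert-butyl (2R,3S,4E)-3-(2,2-dimethoxyethyl)-4-(5,5-dimethylfuran-2(5H)-ylidene)-2-[5-(2-methyl-1,3-dioxolan-2-yl)pent-1-en-2-yl]-5-oxopentanoate
Conditions: MnO2 (activated, excess), CH2Cl2, rt
Reagents that add atoms: none
Why: Allylic oxidation with activated MnO2 converts the primary alcohol on the acid-sensitive dienyl ether into the push–pull enal under neutral conditions, with alkene geometry and both stereocentres unaffected.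

Step 16
Reactants: 22 tert-butyl (2R,3S,4E)-3-(2,2-dimethoxyethyl)-4-(5,5-dimethylfuran-2(5H)-ylidene)-2-[5-(2-methyl-1,3-dioxolan-2-yl)pent-1-en-2-yl]-5-oxopentanoate
Product: 23 (2R,3S,4E)-4-(5,5-dimethylfuran-2(5H)-ylidene)-5-oxo-2-(6-oxohept-1-en-2-yl)-3-(2-oxoethyl)pentanoic acid (CNP0150297.1)
Conditions: TFA/CH2Cl2/H2O (4:4:1), 0 °C to rt
Reagents that add atoms: water, O
Why: Acid-mediated global deprotection, in which alkyl–oxygen cleavage of the tert-butyl ester and hydrolysis of the dimethyl acetal and the dioxolane should unveil acid, aldehyde and ketone, the dienyl ether being deactivated toward protonation as a vinylogous ester of the enal and neither stereocentre being enolised in cold acid.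

**Compound list**

1 | 2-(3-chloropropyl)-2-methyl-1,3-dioxolane | CC1(CCCCl)OCCO1 | starting material
2 | prop-2-yn-1-ol | C#CCO | starting material
3 | [3-(2-methyl-1,3-dioxolan-2-yl)propyl]magnesium chloride | CC1(CCC[Mg]Cl)OCCO1 | intermediate
4 | 2-[3-(2-methyl-1,3-dioxolan-2-yl)propyl]prop-2-en-1-ol | C=C(CO)CCCC1(C)OCCO1 | intermediate
5 | 2-methylidene-5-(2-methyl-1,3-dioxolan-2-yl)pentanal | C=C(C=O)CCCC1(C)OCCO1 | intermediate
6 | nitromethane | C[N+](=O)[O-] | starting material
7 | racemic 3-methylidene-6-(2-methyl-1,3-dioxolan-2-yl)-1-nitrohexan-2-ol | C=C(CCCC1(C)OCCO1)C(O)C[N+](=O)[O-] | intermediate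
8 | racemic 3-methylidene-6-(2-methyl-1,3-dioxolan-2-yl)-1-nitrohexan-2-yl methanesulfonate | C=C(CCCC1(C)OCCO1)C(OS(C)(=O)=O)C[N+](=O)[O-] | intermediate
9 | 2-methyl-2-[(5E)-4-methylidene-6-nitrohex-5-en-1-yl]-1,3-dioxolane | C=C(CCCC1(C)OCCO1)/C=C/[N+](=O)[O-] | intermediate
10 | methyl 4,4-dimethoxybutanoate | COC(=O)CCC(OC)OC | starting material
11 | 4,4-dimethoxybutanal | O=CCCC(OC)OC | intermediate
12 | (2S,3R)-2-(2,2-dimethoxyethyl)-4-methylidene-7-(2-methyl-1,3-dioxolan-2-yl)-3-(nitromethyl)heptanal | C=C(CCCC1(C)OCCO1)[C@H](C[N+](=O)[O-])[C@H](CC(OC)OC)C=O | intermediate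
13 | (3S,4R)-3-(2,2-dimethoxyethyl)-5-methylidene-8-(2-methyl-1,3-dioxolan-2-yl)-4-(nitromethyl)oct-1-yne | C=C(CCCC1(C)OCCO1)[C@H](C[N+](=O)[O-])[C@H](CC(OC)OC)C#C | intermediate
14 | (2R,3S)-3-(2,2-dimethoxyethyl)-2-[5-(2-methyl-1,3-dioxolan-2-yl)pent-1-en-2-yl]pent-4-ynoic acid | C=C(CCCC1(C)OCCO1)[C@H](C(=O)O)[C@H](CC(OC)OC)C#C | intermediate
15 | tert-butyl (2R,3S)-3-(2,2-dimethoxyethyl)-2-[5-(2-methyl-1,3-dioxolan-2-yl)pent-1-en-2-yl]pent-4-ynoate | C=C(CCCC1(C)OCCO1)[C@H](C(=O)OC(C)(C)C)[C@H](CC(OC)OC)C#C | intermediate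
16 | 2-methylbut-3-yn-2-ol | CC(C)(O)C#C | starting material
17 | 4-iodo-2-methylbut-3-yn-2-ol | CC(C)(O)C#CI | intermediate
18 | (3Z)-4-iodo-2-methylbut-3-en-2-ol | CC(C)(O)/C=C\I | intermediate
19 | tert-butyl (2R,3S,6Z)-3-(2,2-dimethoxyethyl)-8-hydroxy-8-methyl-2-[5-(2-methyl-1,3-dioxolan-2-yl)pent-1-en-2-yl]non-6-en-4-ynoate | C=C(CCCC1(C)OCCO1)[C@H](C(=O)OC(C)(C)C)[C@H](CC(OC)OC)C#C/C=C\C(C)(C)O | intermediate
20 | 1-tert-butyl 5-methyl (2R,3S,4E)-3-(2,2-dimethoxyethyl)-4-(5,5-dimethylfuran-2(5H)-ylidene)-2-[5-(2-methyl-1,3-dioxolan-2-yl)pent-1-en-2-yl]pentanedioate | C=C(CCCC1(C)OCCO1)[C@H](C(=O)OC(C)(C)C)[C@H](CC(OC)OC)/C(C(=O)OC)=C2/C=CC(C)(C)O2 | intermediate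
21 | tert-butyl (2R,3S,4E)-3-(2,2-dimethoxyethyl)-4-(5,5-dimethylfuran-2(5H)-ylidene)-5-hydroxy-2-[5-(2-methyl-1,3-dioxolan-2-yl)pent-1-en-2-yl]pentanoate | C=C(CCCC1(C)OCCO1)[C@H](C(=O)OC(C)(C)C)[C@H](CC(OC)OC)/C(CO)=C2/C=CC(C)(C)O2 | intermediate
22 | tert-butyl (2R,3S,4E)-3-(2,2-dimethoxyethyl)-4-(5,5-dimethylfuran-2(5H)-ylidene)-2-[5-(2-methyl-1,3-dioxolan-2-yl)pent-1-en-2-yl]-5-oxopentanoate | C=C(CCCC1(C)OCCO1)[C@H](C(=O)OC(C)(C)C)[C@H](CC(OC)OC)/C(C=O)=C2/C=CC(C)(C)O2 | intermediate
23 | (2R,3S,4E)-4-(5,5-dimethylfuran-2(5H)-ylidene)-5-oxo-2-(6-oxohept-1-en-2-yl)-3-(2-oxoethyl)pentanoic acid | C=C(CCCC(C)=O)[C@H](C(=O)O)[C@H](CC=O)/C(C=O)=C1/C=CC(C)(C)O1 | target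

**Step count and risks**

Total step count: 16. Longest linear sequence: 13 (steps 1–4, 6–9, 12–16).

Steps most likely to fail:

Step 13. The hindered, fully substituted C5–palladium bond may be protonated before CO inserts, or the branched internal alkyne may be activated too slowly, so that cycloisomerisation without carbonylation or no reaction takes over. The fallback separates ring closure from carbonylation. It sets out from 19: iodocyclisation (I2, NaHCO3, MeCN, 0 °C) adds the C9 hydroxyl and iodine anti across C5≡C6 in the 5-exo-dig mode and should give the iodoalkylidene dihydrofuran F1. Methoxycarbonylation of this alkenyl iodide (Pd(PPh3)4, CO 1 atm, MeOH, Et3N, 50 °C) proceeds with retention at C5 and comes back to the route at 20.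

Step 16. While the slow tert-butyl cleavage runs, the acid may move the 1,1-disubstituted alkene into conjugation with the carboxyl (erasing C3) or drive a Prins-type closure of the freed aldehyde onto that alkene. The fallback changes the carboxyl protection to an ester that ionises in very dilute acid yet is as hindered toward hydride as the tert-butyl ester. It sets out from 14: esterification with 2-phenylpropan-2-yl 2,2,2-trichloroacetimidate (CH2Cl2, rt) should give the cumyl alkynoate F2. Coupling with 18 as in step 12 gives the cumyl enynol F3, and the cyclisation–methoxycarbonylation of step 13 gives the cumyl methyl diester F4. Reduction as in step 14 gives the cumyl ester allylic alcohol F5, and MnO2 as in step 15 gives the cumyl ester enal F6. Treatment with 1–2 % TFA in wet CH2Cl2 at 0 °C, completed if needed by brief 1 M aq. HCl/THF for the dioxolane, then releases acid, aldehyde and ketone and comes back to the route at 23.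

Step 7. Carbonate in methanol may epimerise C4 of the γ-nitro aldehyde or draw the nitronate into nitro-aldol side reactions before the homologation is complete. The fallback builds the alkyne through a dibromoalkene under non-basic conditions and postpones the base until the nitro group is gone. It sets out from 12: Ramirez olefination (CBr4, PPh3, Zn, CH2Cl2, 0 °C) should give the dibromoalkene nitro compound F7. The nitrite oxidation of step 8 then gives the dibromoalkenyl acid F8. Treatment with n-BuLi (3.3 equiv, THF, −78 °C; carboxylate formation, bromine–lithium exchange, Fritsch–Buttenberg–Wiechell rearrangement) and NH4Cl quench comes back to the route at 14.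

Further compounds
F1 | step 13 | iodoalkylidene dihydrofuran (tert-butyl (2R,3S,4E)-3-(2,2-dimethoxyethyl)-4-(5,5-dimethylfuran-2(5H)-ylidene)-4-iodo-2-[5-(2-methyl-1,3-dioxolan-2-yl)pent-1-en-2-yl]butanoate) | C=C(CCCC1(C)OCCO1)[C@H](C(=O)OC(C)(C)C)[C@H](CC(OC)OC)/C(I)=C2/C=CC(C)(C)O2
F2 | step 16 | cumyl alkynoate (2-phenylpropan-2-yl (2R,3S)-3-(2,2-dimethoxyethyl)-2-[5-(2-methyl-1,3-dioxolan-2-yl)pent-1-en-2-yl]pent-4-ynoate) | C=C(CCCC1(C)OCCO1)[C@H](C(=O)OC(C)(C)c2ccccc2)[C@H](CC(OC)OC)C#C
F3 | step 16 | cumyl enynol (2-phenylpropan-2-yl (2R,3S,6Z)-3-(2,2-dimethoxyethyl)-8-hydroxy-8-methyl-2-[5-(2-methyl-1,3-dioxolan-2-yl)pent-1-en-2-yl]non-6-en-4-ynoate) | C=C(CCCC1(C)OCCO1)[C@H](C(=O)OC(C)(C)c2ccccc2)[C@H](CC(OC)OC)C#C/C=C\C(C)(C)O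
F4 | step 16 | cumyl methyl diester (5-methyl 1-(2-phenylpropan-2-yl) (2R,3S,4E)-3-(2,2-dimethoxyethyl)-4-(5,5-dimethylfuran-2(5H)-ylidene)-2-[5-(2-methyl-1,3-dioxolan-2-yl)pent-1-en-2-yl]pentanedioate) | C=C(CCCC1(C)OCCO1)[C@H](C(=O)OC(C)(C)c2ccccc2)[C@H](CC(OC)OC)/C(C(=O)OC)=C3/C=CC(C)(C)O3
F5 | step 16 | cumyl ester allylic alcohol (2-phenylpropan-2-yl (2R,3S,4E)-3-(2,2-dimethoxyethyl)-4-(5,5-dimethylfuran-2(5H)-ylidene)-5-hydroxy-2-[5-(2-methyl-1,3-dioxolan-2-yl)pent-1-en-2-yl]pentanoate) | C=C(CCCC1(C)OCCO1)[C@H](C(=O)OC(C)(C)c2ccccc2)[C@H](CC(OC)OC)/C(CO)=C3/C=CC(C)(C)O3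
F6 | step 16 | cumyl ester enal (2-phenylpropan-2-yl (2R,3S,4E)-3-(2,2-dimethoxyethyl)-4-(5,5-dimethylfuran-2(5H)-ylidene)-2-[5-(2-methyl-1,3-dioxolan-2-yl)pent-1-en-2-yl]-5-oxopentanoate) | C=C(CCCC1(C)OCCO1)[C@H](C(=O)OC(C)(C)c2ccccc2)[C@H](CC(OC)OC)/C(C=O)=C3/C=CC(C)(C)O3
F7 | step 7 | dibromoalkene nitro compound ((3S,4R)-1,1-dibromo-3-(2,2-dimethoxyethyl)-5-methylidene-8-(2-methyl-1,3-dioxolan-2-yl)-4-(nitromethyl)oct-1-ene) | C=C(CCCC1(C)OCCO1)[C@H](C[N+](=O)[O-])[C@H](CC(OC)OC)C=C(Br)Br
F8 | step 7 | dibromoalkenyl acid ((2R,3S)-5,5-dibromo-3-(2,2-dimethoxyethyl)-2-[5-(2-methyl-1,3-dioxolan-2-yl)pent-1-en-2-yl]pent-4-enoic acid) | C=C(CCCC1(C)OCCO1)[C@H](C(=O)O)[C@H](CC(OC)OC)C=C(Br)Br
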